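Everything rests on cutting the C5–C6 bond of ring B. In the forward sense a chiral carbene turns the C6 aldehyde of an achiral dienone into an acyl anion equivalent that adds to C5 (Stetter reaction); this one operation closes ring B, sets quaternary C10 and places the C3 and C6 oxygens in a 1,4-relationship across C4–C5. The feature exploited is that ring A can be drawn as a cyclohexadienone in which C10 carries the methyl group and the tether, so its halves C1=C2 and C4=C5 are enantiotopic and choosing one fixes C10. The precursor is 4-methyl-4-(4-oxobutyl)cyclohexa-2,5-dien-1-one, five steps from ε-caprolactone, iodomethane and methyl vinyl ketone.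

Key step: step 6

Remark on the chemistry: eudesmane numbering (C1–C15) is used for all bicyclic compounds; β is the face of the C10 methyl group.
Assumption: the antipode of the aminoindanol-derived triazolium salt that selects the required enone arm is identified in a pilot run; both antipodes are accessible.
Assumption: the trans ring fusion and the equatorial C7 side chain are reached by enolisation of the C6 ketone (steps 6 and 8); this equilibrium is a prediction and is treated as such below.

Step 1
Reactants: 1 ε-caprolactone; 2 iodomethane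
Product: 3 3-methyloxepan-2-one (racemic)
Conditions: LiN(i-Pr)2, THF, −78 °C; MeI, −78 → −40 °C
Reagents that add atoms: iodomethane, CI
Why: Lactone enolate alkylation: the lithium enolate formed at −78 °C should be C-methylated before ring-opening oligomerisation competes, and the new α-centre is racemic and is erased in step 4.

Step 2
Reactants: 3 3-methyloxepan-2-one
Product: 4 6-hydroxy-2-methylhexanal (racemic; in equilibrium with its lactol 3-methyloxepan-2-ol)
Conditions: i-Bu2AlH (1.05 equiv), CH2Cl2, −78 °C; aqueous work-up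
Reagents that add atoms: none
Why: Partial reduction of a lactone with i-Bu2AlH stops at the tetrahedral aluminate at low temperature, which should release the hydroxy aldehyde/lactol on work-up.

Step 3
Reactants: 4 6-hydroxy-2-methylhexanal; 5 methyl vinyl ketone
Product: 7 4-(4-hydroxybutyl)-4-methylcyclohex-2-en-1-one (racemic), via Michael adduct 6 (not isolated)
Conditions: pyrrolidine (0.3 equiv), AcOH (0.3 equiv), toluene, rt then reflux (Dean–Stark)
Reagents that add atoms: methyl vinyl ketone, CC(=O)C=C
Why: Robinson annulation under enamine catalysis: the enamine of the α-branched aldehyde adds to the vinyl ketone and the 1,5-keto aldehyde closes by aldol condensation to the 4,4-disubstituted cyclohexenone, whose quaternary centre is racemic and becomes prochiral in step 4.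

Step 4
Reactants: 7 4-(4-hydroxybutyl)-4-methylcyclohex-2-en-1-one
Product: 8 4-(4-hydroxybutyl)-4-methylcyclohexa-2,5-dien-1-one
Conditions: DDQ (1.5 equiv), dioxane, reflux
Reagents that add atoms: none
Why: Quinone dehydrogenation of a 4,4-disubstituted cyclohexenone should introduce the second ring double bond, which makes the quaternary carbon prochiral, while the saturated primary alcohol is left alone.

Step 5
Reactants: 8 4-(4-hydroxybutyl)-4-methylcyclohexa-2,5-dien-1-one
Product: 9 4-methyl-4-(4-oxobutyl)cyclohexa-2,5-dien-1-one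
Conditions: TEMPO (10 mol %), PhI(OAc)2 (1.1 equiv), CH2Cl2, rt
Reagents that add atoms: none
Why: Oxoammonium (TEMPO) oxidation should stop at the aldehyde and leave the cross-conjugated dienone untouched, so the sensitive keto aldehyde is made directly before use.

Step 6
Reactants: 9 4-methyl-4-(4-oxobutyl)cyclohexa-2,5-dien-1-one
Product: 11 trans-10-methyl-Δ1-octalin-3,6-dione (11,12,13,15-tetranoreudesm-1-ene-3,6-dione; 5α-H; 10β-methyl), via cis-fused adduct 10 (not isolated)
Conditions: chiral aminoindanol-derived N-pentafluorophenyl triazolium tetrafluoroborate (20 mol %), KN(SiMe3)2 (20 mol %), toluene, rt; then DBU (0.5 equiv), CH2Cl2, rt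
Reagents that add atoms: none
Why: The free triazolylidene adds to the C6 aldehyde, proton transfer gives the nucleophilic enaminol, its carbon adds to C5 of one enone arm, and collapse of the adduct returns the carbene and leaves the C6 ketone; the closest known reaction type is the carbene-catalysed intramolecular Stetter desymmetrisation of 4,4-disubstituted cyclohexadienones, established for five-membered closures and applied here to a six-membered one. Ring B closes in the 6-exo-trig mode, since C4 of the attacked C4=C5 bond stays outside the new ring. C10 is set by the chiral carbene, which must choose between the two enantiotopic arms, and the substrate supports this by offering each arm only one reachable β-carbon and no enolisable position on the dienone. C5 is first set by the tether, which can deliver C6 only to the face that carries C9 and therefore gives the cis-fused adduct 10. As C5 then lies α to the new ketone, DBU is expected to equilibrate it by enolisation toward the trans-fused dione 11, in analogy to the 5β to 5α change of steroidal 3,6-diones, and cis isomer left at equilibrium would be separated and resubmitted to the base.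

Step 7
Reactants: 11 trans-10-methyl-Δ1-octalin-3,6-dione
Product: 12 3β-hydroxy-11,12,13,15-tetranoreudesm-1-en-6-one (5α-H; 10β-methyl)
Conditions: CeCl3·7H2O (1.1 equiv), NaBH4 (1.0 equiv), MeOH, −78 °C
Reagents that add atoms: none
Why: Luche reduction: the cerium-activated, unhindered enone carbonyl at C3 should be reduced 1,2 in preference to the saturated C6 ketone, which lies next to the ring fusion under the syn-axial C10 methyl, and axial hydride delivery from the α face gives the 3β-alcohol that masks C3 during the ring B steps and later directs the epoxidation.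

Step 8
Reactants: 12 3β-hydroxy-11,12,13,15-tetranoreudesm-1-en-6-one; 13 methyl bromoacetate
Product: 15 3β-hydroxy-6-oxo-13,15-dinoreudesm-1-en-12-oic acid (5α-H; 7α-H; 10β-methyl), via methyl ester 14 (not isolated)
Conditions: LiN(i-Pr)2 (2.2 equiv), THF, −78 °C; BrCH2CO2Me, DMPU, −78 → −20 °C; then LiOH, H2O/MeOH, rt; 1 M HCl
Reagents that add atoms: methyl bromoacetate, COC(=O)CBr; lithium hydroxide, [Li+].[OH-]
Why: Enolate alkylation followed by saponification: with C3 at the alcohol level C6 is the only carbonyl, so the base should form the less substituted C7 enolate (the alkoxide is a spectator) and the bromoacetate should alkylate it at carbon, after which hydroxide hydrolyses the ester and is expected to equilibrate the enolisable C7 (and C5) centres to the trans-fused ketone with the equatorial 7β side chain.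

Step 9
Reactants: 15 3β-hydroxy-6-oxo-13,15-dinoreudesm-1-en-12-oic acid
Product: 17 3β-hydroxy-13,15-dinoreudesm-1-en-12,6α-olide (5α-H; 7α-H; 10β-methyl), via hydroxy acid 16 (not isolated)
Conditions: Li (excess), NH3(l)/THF, t-BuOH, −78 °C; NH4Cl; dilute HCl work-up; then CSA (cat.), CH2Cl2, rt
Reagents that add atoms: none
Why: Dissolving-metal (Birch-type) ketone reduction passes through a ketyl and carbanion that are protonated to the more stable equatorial 6α-alcohol (a hydride reagent would instead give the axial 6β-epimer, syn-axial to the C10 methyl), the carboxylate, the allylic alkoxide and the isolated C1=C2 bond being inert, and acid then closes the trans-diequatorial hydroxy acid to the trans-fused γ-lactone.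

Step 10
Reactants: 17 3β-hydroxy-13,15-dinoreudesm-1-en-12,6α-olide
Product: 18 1β,2β-epoxy-3β-hydroxy-13,15-dinoreudesman-12,6α-olide
Conditions: VO(acac)2 (5 mol %), t-BuOOH (1.5 equiv), CH2Cl2, 0 °C → rt
Reagents that add atoms: tert-butyl hydroperoxide, CC(C)(C)OO
Why: Hydroxyl-directed vanadium-catalysed epoxidation should deliver the oxygen to the face of the allylic 3β-hydroxyl, which sets C1 and C2 as the 1β,2β-epoxide despite the neighbouring angular methyl, as in the syn epoxidation of steroidal 4-en-3β-ols.

Step 11
Reactants: 18 1β,2β-epoxy-3β-hydroxy-13,15-dinoreudesman-12,6α-olide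
Product: 19 1β,2β-epoxy-3-oxo-13,15-dinoreudesman-12,6α-olide
Conditions: DMP (1,1,1-triacetoxy-1,1-dihydro-1,2-benziodoxol-3(1H)-one, 1.3 equiv), CH2Cl2, 0 °C → rt
Reagents that add atoms: none
Why: Periodinane oxidation of the secondary epoxy alcohol should give the α,β-epoxy ketone without touching epoxide or lactone; no stereocentre is formed and C3 is returned to the ketone level for the C4 chemistry.

Step 12
Reactants: 19 1β,2β-epoxy-3-oxo-13,15-dinoreudesman-12,6α-olide; 20 dimethylmethyleneammonium iodide
Product: 21 13,15-bis(dimethylamino)-1β,2β-epoxy-3-oxoeudesman-12,6α-olide (mixture of C4 and C11 epimers)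
Conditions: LiN(i-Pr)2 (2.3 equiv), THF, −78 °C; 20 (3 equiv), −78 °C → rt
Reagents that add atoms: dimethylmethyleneammonium iodide, C=[N+](C)C.[I-]
Why: Double Mannich reaction: excess base should form the ketone enolate, which can only lie toward C4 because C2 is an epoxide carbon, together with the lactone enolate at C11, and both are aminomethylated by the iminium salt, the new C4 and C11 centres being of no consequence because step 14 removes them.

Step 13
Reactants: 21 13,15-bis(dimethylamino)-1β,2β-epoxy-3-oxoeudesman-12,6α-olide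
Product: 22 13,15-bis(dimethylamino)-1β-hydroxy-3-oxoeudesman-12,6α-olide
Conditions: SmI2 (2.5 equiv), THF/MeOH, −90 °C
Reagents that add atoms: none
Why: Reductive cleavage of an α,β-epoxy ketone by SmI2 breaks only the C2–O bond next to the carbonyl, so the C1–O bond and the 1β configuration set in step 10 are kept (conjugate addition or nucleophilic epoxidation of the ring A enone would instead give the 1α series), while amines and lactone are inert.

Step 14
Reactants: 22 13,15-bis(dimethylamino)-1β-hydroxy-3-oxoeudesman-12,6α-olide; 2 iodomethane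
Product: 24 1β-hydroxy-3-oxoeudesma-4(15),11(13)-dien-12,6α-olide, via bis(trimethylammonium) diiodide 23 (not isolated)
Conditions: MeI (excess), MeOH/CH2Cl2, rt; then aq. NaHCO3, EtOAc, rt
Reagents that add atoms: none
Why: Exhaustive N-methylation and mild base should trigger E1cB loss of trimethylamine from both β-ammonium carbonyl units (Mannich-base methylenation), which gives the C4=C15 and C11=C13 methylenes at a stage where C6 is no longer a ketone, so the ring A double bond cannot move into conjugation with ring B.

Step 15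
Reactants: 24 1β-hydroxy-3-oxoeudesma-4(15),11(13)-dien-12,6α-olide
Product: 25 1β,3β-dihydroxyeudesma-4(15),11(13)-dien-12,6α-olide
Conditions: CeCl3·7H2O (1.1 equiv), NaBH4 (1.0 equiv), MeOH, −78 °C
Reagents that add atoms: none
Why: Luche reduction should add hydride 1,2 to the exo-methylene ketone along the axial α trajectory of the chair-locked ring A, which gives the equatorial 3β-allylic alcohol, and the α-methylene lactone is expected to survive at this temperature.

Step 16
Reactants: 25 1β,3β-dihydroxyeudesma-4(15),11(13)-dien-12,6α-olide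
Product: 26 1β,3β-bis(tert-butyldimethylsilyloxy)eudesma-4(15),11(13)-dien-12,6α-olide
Conditions: TBSOTf (2.6 equiv), 2,6-lutidine, CH2Cl2, −78 → 0 °C
Reagents that add atoms: tert-butyldimethylsilyl triflate, CC(C)(C)[Si](C)(C)OS(=O)(=O)C(F)(F)F
Why: Silyl ether formation with the silyl triflate should protect both secondary alcohols, including the hindered 1β-hydroxyl next to C10, so that only the C6 hydroxyl released in step 17 can be acylated.

Step 17
Reactants: 26 1β,3β-bis(tert-butyldimethylsilyloxy)eudesma-4(15),11(13)-dien-12,6α-olide; 2 iodomethane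
Product: 28 methyl 1β,3β-bis(tert-butyldimethylsilyloxy)-6α-hydroxyeudesma-4(15),11(13)-dien-12-oate, via lithium carboxylate 27 (not isolated)
Conditions: LiOH·H2O (1.1 equiv), THF/H2O, 0 °C → rt; evaporation; MeI, DMF, 0 °C → rt
Reagents that add atoms: lithium hydroxide, [Li+].[OH-]; iodomethane, CI
Why: Lactone saponification followed by carboxylate O-alkylation: hydroxide opens the lactone irreversibly and the salt is methylated without passing through the free hydroxy acid, which limits re-lactonisation and leaves C6 untouched.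

Step 18
Reactants: 29 ethyl 2-(hydroxymethyl)acrylate
Product: 30 ethyl 2-[(tert-butyldimethylsilyloxy)methyl]acrylate
Conditions: TBSCl, imidazole, DMF, 0 °C → rt
Reagents that add atoms: tert-butyldimethylsilyl chloride, CC(C)(C)[Si](C)(C)Cl
Why: Standard silylation of a primary alcohol masks the hydroxymethyl group of the acyl fragment.

Step 19
Reactants: 30 ethyl 2-[(tert-butyldimethylsilyloxy)methyl]acrylate
Product: 31 2-[(tert-butyldimethylsilyloxy)methyl]acrylic acid
Conditions: LiOH, THF/H2O, 0 °C; dilute HCl to pH 4
Reagents that add atoms: lithium hydroxide, [Li+].[OH-]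
Why: Ester saponification under cold dilute base should leave the primary silyl ether and the acrylate double bond intact.

Step 20
Reactants: 28 methyl 1β,3β-bis(tert-butyldimethylsilyloxy)-6α-hydroxyeudesma-4(15),11(13)-dien-12-oate; 31 2-[(tert-butyldimethylsilyloxy)methyl]acrylic acid
Product: 33 methyl 1β,3β-bis(tert-butyldimethylsilyloxy)-6α-{2-[(tert-butyldimethylsilyloxy)methyl]acryloyloxy}eudesma-4(15),11(13)-dien-12-oate, via mixed anhydride 32 (not isolated)
Conditions: 31, 2,4,6-trichlorobenzoyl chloride, Et3N, toluene, rt; then 28, DMAP, rt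
Reagents that add atoms: none
Why: Yamaguchi esterification: DMAP attacks the mixed anhydride at the acryloyl carbonyl and the acylpyridinium acylates the equatorial 6α-hydroxyl with retention at C6, acylation being expected to outpace re-closure of the hydroxy ester to the lactone.

Step 21
Reactants: 33 methyl 1β,3β-bis(tert-butyldimethylsilyloxy)-6α-{2-[(tert-butyldimethylsilyloxy)methyl]acryloyloxy}eudesma-4(15),11(13)-dien-12-oate
Product: 34 methyl 1β,3β-dihydroxy-6α-[2-(hydroxymethyl)acryloyloxy]eudesma-4(15),11(13)-dien-12-oate (CNP0247525.1)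
Conditions: HF·pyridine, THF/pyridine, 0 °C → rt
Reagents that add atoms: none
Why: Buffered fluoride desilylation should cleave the three silyl ethers without hydrolysing or migrating either acrylate ester, which releases the target.

Compound list
1 | ε-caprolactone (oxepan-2-one) | O=C1CCCCCO1 | starting material
2 | iodomethane | CI | starting material
3 | 3-methyloxepan-2-one (racemic) | CC1CCCCOC1=O | intermediate
4 | 6-hydroxy-2-methylhexanal (racemic; open form of the lactol) | CC(CCCCO)C=O | intermediate
5 | methyl vinyl ketone (but-3-en-2-one) | CC(=O)C=C | starting material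
6 | 2-(4-hydroxybutyl)-2-methyl-5-oxohexanal (racemic Michael adduct) | CC(=O)CCC(C)(CCCCO)C=O | intermediate (not isolated)
7 | 4-(4-hydroxybutyl)-4-methylcyclohex-2-en-1-one (racemic) | CC1(CCCCO)CCC(=O)C=C1 | intermediate
8 | 4-(4-hydroxybutyl)-4-methylcyclohexa-2,5-dien-1-one | CC1(CCCCO)C=CC(=O)C=C1 | intermediate
9 | 4-methyl-4-(4-oxobutyl)cyclohexa-2,5-dien-1-one | O=CCCCC1(C)C=CC(=O)C=C1 | intermediate
10 | cis-10-methyl-Δ1-octalin-3,6-dione (5β-H; 10β-methyl) | O=C1[C@@H]2CC(=O)C=C[C@]2(C)CCC1 | intermediate (not isolated)
11 | trans-10-methyl-Δ1-octalin-3,6-dione (11,12,13,15-tetranoreudesm-1-ene-3,6-dione; 5α-H; 10β-methyl) | O=C1[C@H]2CC(=O)C=C[C@]2(C)CCC1 | intermediate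
12 | 3β-hydroxy-11,12,13,15-tetranoreudesm-1-en-6-one (5α-H; 10β-methyl) | O=C1[C@H]2C[C@@H](O)C=C[C@]2(C)CCC1 | intermediate
13 | methyl bromoacetate | COC(=O)CBr | starting material
14 | methyl 3β-hydroxy-6-oxo-13,15-dinoreudesm-1-en-12-oate (C7 epimers) | O=C1[C@H]2C[C@@H](O)C=C[C@]2(C)CCC1CC(=O)OC | intermediate (not isolated)
15 | 3β-hydroxy-6-oxo-13,15-dinoreudesm-1-en-12-oic acid (5α-H; 7α-H; 10β-methyl) | O=C1[C@H]2C[C@@H](O)C=C[C@]2(C)CC[C@H]1CC(=O)O | intermediate
16 | 3β,6α-dihydroxy-13,15-dinoreudesm-1-en-12-oic acid | O[C@@H]1[C@H]2C[C@@H](O)C=C[C@]2(C)CC[C@H]1CC(=O)O | intermediate (not isolated)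
17 | 3β-hydroxy-13,15-dinoreudesm-1-en-12,6α-olide (trans-fused lactone; 5α-H; 7α-H) | O3[C@@H]1[C@H]2C[C@@H](O)C=C[C@]2(C)CC[C@H]1CC3=O | intermediate
18 | 1β,2β-epoxy-3β-hydroxy-13,15-dinoreudesman-12,6α-olide | O3[C@@H]1[C@H]2C[C@@H](O)[C@H]4O[C@H]4[C@]2(C)CC[C@H]1CC3=O | intermediate
19 | 1β,2β-epoxy-3-oxo-13,15-dinoreudesman-12,6α-olide | O3[C@@H]1[C@H]2CC(=O)[C@H]4O[C@H]4[C@]2(C)CC[C@H]1CC3=O | intermediate
20 | dimethylmethyleneammonium iodide | C=[N+](C)C.[I-] | starting material
21 | 13,15-bis(dimethylamino)-1β,2β-epoxy-3-oxoeudesman-12,6α-olide (C4 and C11 epimers) | O3[C@@H]1[C@H]2C(CN(C)C)C(=O)[C@H]4O[C@H]4[C@]2(C)CC[C@H]1C(CN(C)C)C3=O | intermediate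
22 | 13,15-bis(dimethylamino)-1β-hydroxy-3-oxoeudesman-12,6α-olide (C4 and C11 epimers) | O3[C@@H]1[C@H]2C(CN(C)C)C(=O)C[C@@H](O)[C@]2(C)CC[C@H]1C(CN(C)C)C3=O | intermediate
23 | 1β-hydroxy-3-oxo-13,15-bis(trimethylammonio)eudesman-12,6α-olide diiodide | O3[C@@H]1[C@H]2C(C[N+](C)(C)C)C(=O)C[C@@H](O)[C@]2(C)CC[C@H]1C(C[N+](C)(C)C)C3=O.[I-].[I-] | intermediate (not isolated)
24 | 1β-hydroxy-3-oxoeudesma-4(15),11(13)-dien-12,6α-olide | O3[C@@H]1[C@H]2C(=C)C(=O)C[C@@H](O)[C@]2(C)CC[C@H]1C(=C)C3=O | intermediate
25 | 1β,3β-dihydroxyeudesma-4(15),11(13)-dien-12,6α-olide | O3[C@@H]1[C@H]2C(=C)[C@@H](O)C[C@@H](O)[C@]2(C)CC[C@H]1C(=C)C3=O | intermediate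
26 | 1β,3β-bis(tert-butyldimethylsilyloxy)eudesma-4(15),11(13)-dien-12,6α-olide | O3[C@@H]1[C@H]2C(=C)[C@@H](O[Si](C)(C)C(C)(C)C)C[C@@H](O[Si](C)(C)C(C)(C)C)[C@]2(C)CC[C@H]1C(=C)C3=O | intermediate
27 | lithium 1β,3β-bis(tert-butyldimethylsilyloxy)-6α-hydroxyeudesma-4(15),11(13)-dien-12-oate | O[C@@H]1[C@H]2C(=C)[C@@H](O[Si](C)(C)C(C)(C)C)C[C@@H](O[Si](C)(C)C(C)(C)C)[C@]2(C)CC[C@H]1C(=C)C(=O)[O-].[Li+] | intermediate (not isolated)
28 | methyl 1β,3β-bis(tert-butyldimethylsilyloxy)-6α-hydroxyeudesma-4(15),11(13)-dien-12-oate | O[C@@H]1[C@H]2C(=C)[C@@H](O[Si](C)(C)C(C)(C)C)C[C@@H](O[Si](C)(C)C(C)(C)C)[C@]2(C)CC[C@H]1C(=C)C(=O)OC | intermediate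
29 | ethyl 2-(hydroxymethyl)acrylate | C=C(CO)C(=O)OCC | starting material
30 | ethyl 2-[(tert-butyldimethylsilyloxy)methyl]acrylate | C=C(CO[Si](C)(C)C(C)(C)C)C(=O)OCC | intermediate
31 | 2-[(tert-butyldimethylsilyloxy)methyl]acrylic acid | C=C(CO[Si](C)(C)C(C)(C)C)C(=O)O | intermediate
32 | 2-[(tert-butyldimethylsilyloxy)methyl]acrylic 2,4,6-trichlorobenzoic anhydride | C=C(CO[Si](C)(C)C(C)(C)C)C(=O)OC(=O)c1c(Cl)cc(Cl)cc1Cl | intermediate (not isolated)
33 | methyl 1β,3β-bis(tert-butyldimethylsilyloxy)-6α-{2-[(tert-butyldimethylsilyloxy)methyl]acryloyloxy}eudesma-4(15),11(13)-dien-12-oate | C=C(CO[Si](C)(C)C(C)(C)C)C(=O)O[C@@H]1[C@H]2C(=C)[C@@H](O[Si](C)(C)C(C)(C)C)C[C@@H](O[Si](C)(C)C(C)(C)C)[C@]2(C)CC[C@H]1C(=C)C(=O)OC | intermediate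
34 | methyl 1β,3β-dihydroxy-6α-[2-(hydroxymethyl)acryloyloxy]eudesma-4(15),11(13)-dien-12-oate (CNP0247525.1; 5α-H; 7α-H; 10β-methyl) | C=C(CO)C(=O)O[C@@H]1[C@H]2C(=C)[C@@H](O)C[C@@H](O)[C@]2(C)CC[C@H]1C(=C)C(=O)OC | target

Total step count: 21. Longest linear sequence: 19 steps (steps 1–17, 20 and 21); steps 18 and 19 prepare the acyl fragment.

Steps most likely to fail

1. Step 6. The six-membered acyl-anion closure from an enolisable aliphatic aldehyde may be outrun by aldol or enol Michael reactions of the aldehyde, and the carbene may tell the two enone arms apart poorly. The base-mediated inversion at C5 may also stall at a cis/trans mixture, because in a bicyclic 10-methyl-6-decalone the two fusions can be close in energy. The fallback keeps the C5–C6 disconnection but uses a nitronate as the acyl anion equivalent. It sets out from 8: iodination (I2, PPh3, imidazole) gives 4-(4-iodobutyl)-4-methylcyclohexa-2,5-dien-1-one F1, and displacement with NaNO2 in DMF gives 4-methyl-4-(4-nitrobutyl)cyclohexa-2,5-dien-1-one F2. A bifunctional cinchona-alkaloid thiourea then closes ring B by a desymmetrising intramolecular nitro-Michael addition (nitronate carbon C6 to C5), a known reaction type for carbon acids tethered to cyclohexadienones, to give cis-fused 6-nitro-11,12,13,15-tetranoreudesm-1-en-3-one F3. A Nef reaction (NaOMe, then buffered KHSO5) converts the nitro group into the C6 ketone, and the sequence comes back to the route at 10, which is equilibrated to 11 as in step 6.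

2. Step 8. The dianion may be alkylated at oxygen or react sluggishly, and the hydroxide equilibration may settle on cis-fused C5/C7 epimers instead of the trans-fused 7β series. The fallback builds the lactone by carbenoid C–H insertion, so no enolisable centre has to be equilibrated. It sets out from 12: silylation (TBSCl, imidazole) gives 3β-(tert-butyldimethylsilyloxy)-11,12,13,15-tetranoreudesm-1-en-6-one F4, which is reduced at once with Li in NH3 to the equatorial 6α-alcohol 3β-(tert-butyldimethylsilyloxy)-11,12,13,15-tetranoreudesm-1-en-6α-ol F5 while C7 is still a methylene group. Acylation with bromoacetyl bromide gives the 6α-bromoacetate F6, and N,N′-ditosylhydrazine with DBU gives the 6α-diazoacetate F7. Rh2(OAc)4 (or a dirhodium carboxamidate) should then insert the carbenoid into the equatorial C7–H bond with retention to give 3β-(tert-butyldimethylsilyloxy)-13,15-dinoreudesm-1-en-12,6α-olide F8. Bu4NF removes the silyl group and the sequence comes back to the route at 17.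

3. Step 17. During methylation, work-up or the following acylation the C6 hydroxyl may re-close onto C12 with loss of methanol, and hydroxide may add to C13 during the opening. The fallback acylates C6 before the methyl ester exists. It sets out from 27: the dried salt is converted into its alkoxide with LiN(SiMe3)2 at −78 °C and acylated with 2-[(tert-butyldimethylsilyloxy)methyl]acryloyl chloride F9, made from 31 with oxalyl chloride and catalytic DMF. Aqueous work-up hydrolyses any mixed anhydride at C12 and gives 1β,3β-bis(tert-butyldimethylsilyloxy)-6α-{2-[(tert-butyldimethylsilyloxy)methyl]acryloyloxy}eudesma-4(15),11(13)-dien-12-oic acid F10, in which the C6 oxygen can no longer close the lactone. Trimethylsilyldiazomethane in MeOH/toluene then forms the methyl ester and the sequence comes back to the route at 33.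

Further compounds
F1 | step 6 | 4-(4-iodobutyl)-4-methylcyclohexa-2,5-dien-1-one | CC1(CCCCI)C=CC(=O)C=C1
F2 | step 6 | 4-methyl-4-(4-nitrobutyl)cyclohexa-2,5-dien-1-one | CC1(CCCC[N+](=O)[O-])C=CC(=O)C=C1
F3 | step 6 | 6-nitro-11,12,13,15-tetranoreudesm-1-en-3-one (cis-fused; 5β-H; C6 epimers) | [O-][N+](=O)C1[C@@H]2CC(=O)C=C[C@]2(C)CCC1
F4 | step 8 | 3β-(tert-butyldimethylsilyloxy)-11,12,13,15-tetranoreudesm-1-en-6-one | O=C1[C@H]2C[C@@H](O[Si](C)(C)C(C)(C)C)C=C[C@]2(C)CCC1
F5 | step 8 | 3β-(tert-butyldimethylsilyloxy)-11,12,13,15-tetranoreudesm-1-en-6α-ol | O[C@@H]1[C@H]2C[C@@H](O[Si](C)(C)C(C)(C)C)C=C[C@]2(C)CCC1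
F6 | step 8 | 3β-(tert-butyldimethylsilyloxy)-11,12,13,15-tetranoreudesm-1-en-6α-yl bromoacetate | BrCC(=O)O[C@@H]1[C@H]2C[C@@H](O[Si](C)(C)C(C)(C)C)C=C[C@]2(C)CCC1
F7 | step 8 | 3β-(tert-butyldimethylsilyloxy)-11,12,13,15-tetranoreudesm-1-en-6α-yl diazoacetate | [N-]=[N+]=CC(=O)O[C@@H]1[C@H]2C[C@@H](O[Si](C)(C)C(C)(C)C)C=C[C@]2(C)CCC1
F8 | step 8 | 3β-(tert-butyldimethylsilyloxy)-13,15-dinoreudesm-1-en-12,6α-olide | O3[C@@H]1[C@H]2C[C@@H](O[Si](C)(C)C(C)(C)C)C=C[C@]2(C)CC[C@H]1CC3=O
F9 | step 17 | 2-[(tert-butyldimethylsilyloxy)methyl]acryloyl chloride | C=C(CO[Si](C)(C)C(C)(C)C)C(Cl)=O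
F10 | step 17 | 1β,3β-bis(tert-butyldimethylsilyloxy)-6α-{2-[(tert-butyldimethylsilyloxy)methyl]acryloyloxy}eudesma-4(15),11(13)-dien-12-oic acid | C=C(CO[Si](C)(C)C(C)(C)C)C(=O)O[C@@H]1[C@H]2C(=C)[C@@H](O[Si](C)(C)C(C)(C)C)C[C@@H](O[Si](C)(C)C(C)(C)C)[C@]2(C)CC[C@H]1C(=C)C(=O)O
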